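## Structural features

The target (C30H42O6) is made of two guaianolide units, each a cyclopentane fused to a cycloheptane fused to a trans α-methyl-γ-lactone. Guaiane numbering is used throughout: unprimed for the half that keeps the C4=C5 double bond (cyclopentene ring A, cycloheptane ring B, lactone ring C), primed for the saturated half (cyclopentane ring E, cycloheptane ring F, lactone ring G).

The halves are joined by two bonds, C2–C2′ and C3–C5′, which close a new cyclopentane (ring D: C2, C3, C5′, C1′, C2′). Rings D and E together form a bicyclo[2.2.1]heptane with bridgeheads C2′ and C5′ and one-carbon bridge C1′ (also a member of ring F); ring A is fused endo on the C2–C3 bridge.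

Of the fifteen stereocentres, C1, C2, C3, C5′, C4′, C2′ and C1′ are contiguous on or next to the bicycle. C5′ is quaternary (bonded to C1′, C3, C4′, C6′). C4′ carries an endo (α) methyl and an exo (β) hydrogen on a bridge whose exo face lies under the C10′ substituents and whose endo face lies over ring A.

Each half has a tertiary alcohol at C10 (β-hydroxy, α-methyl, next to ring-fusion carbon C1) and the C6, C7, C11 lactone centres of α-santonin. The C10 configuration is opposite to the one that the photochemical entry from santonin delivers.

Fragile points are the tertiary alcohols (elimination, in the unprimed half toward conjugation with C4=C5), the electron-rich tetrasubstituted C4=C5 bond, the epimerizable C11 and C1 positions, and the strained bicycle under cationic conditions.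

The structure hides a symmetry. The C2–C2′ bond joins the same carbon of two identical C15 units, so only the second bond, C3–C5′, makes the halves different. The oxidation pattern of the primed half (C3′H2 and C4′H next to quaternary C5′) is that of a polar addition to C5′ with hydrogen delivered to C4′. The key step exploits this: it closes ring D through the C3–C5′ bond inside a C2-symmetric, C2–C2′-linked dimer and sets C3, C5′ and C4′ in the same event.

The real difficulty is the quaternary C5′ inside the bicycle, the C4′ configuration, and telling two identical halves apart.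

## Logic of the disconnections

**15 to 14.** The C10–CH3 and C10′–CH3 bonds are cut. The tertiary carbinols have the configuration opposite to the photochemical entry, and a methyl nucleophile added to a C10 ketone on the face syn to H-1 (H-1′) places the hydroxyl β as required. Two stereocentres disappear. The forward step must add to two ketones in the presence of two lactones, on the correct face, without enolizing C1 or C1′.

**14 to 10 (through 12 and 11, with 13 in passing).** No skeletal bond is cut. Each C10 ketone is traced to an exocyclic methylene, that to the tertiary alcohol of opposite configuration, and that to its acetate. This returns the C10 centres to the configuration the photoreaction gives. The forward steps need exocyclic regiochemistry in the dehydration and an oxidative cleavage that spares C4=C5.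

**10 to 8 (through 9).** The C3′ methylene is traced to a ketone. The ketone is the trace left by the key step. The forward deoxygenation must not epimerize C4′ next to it and must leave lactones and acetates alone.

**8 to 5 (through 7 and 6).** The C3–C5′ bond is cut, the C4′ hydrogen is returned to C3′ (ketone back to carbinol), and a hydroxyl is placed on C3. This removes ring D, the bicycle, the quaternary centre and the stereocentres C3, C5′ and C4′, and leaves a C2-symmetric diol in which both halves carry the same allylic alcohol. The forward step must ionize one alcohol, close at C5′ and not at C4′, and end by hydride shift with retention of face.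

**5 to 4.** The two carbinols are traced to the two enone carbonyls. Hydride has to enter anti to the other half on the adjacent C2, because the C3′ hydrogen later becomes the C4′ hydrogen.

**4 to 2 (through 3).** The C2–C2′ bond is cut into two identical α′-enolates. This halves the molecule at its only symmetric bond. The forward oxidative coupling must be α′-regioselective and must form both ends of the bond on the α face.

**2 to 1.** The 5-7 skeleton is traced to the 6-6 cross-conjugated dienone by reconnecting C5–C10, cutting C1–C5 and removing acetate. All of C6, C7, C11 and the carbon skeleton come from 1. The forward step is a photochemical dienone rearrangement run in the acid that supplies the C10 acetate.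

## Other disconnections considered

**Alternative 1:** Cut C2–C2′ and C3–C5′ together. Forward key step: thermal [4+2] cyclodimerization of the guaia-2,4-dienolide A1 (from 2 by reduction and dehydration) to the norbornene A2, then hydrogenation of C3′=C4′ and the same C10 correction. This is the disconnection that comes to mind first. It leaves C4′ to an intermolecular hydrogenation of A2 in which the exo face of C3′=C4′ lies under the C10′ substituents and the endo face over ring A, so neither face is clearly open. A1 is also a cyclopentadiene with an sp3 C1–H that can scramble by 1,5-hydrogen shifts before it dimerizes. The chosen plan sets C4′ by an intramolecular hydrogen shift and does not depend on a free cyclopentadiene.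

**Alternative 2:** Cut C3–C5′ reductively in 4. Forward key step: SmI2-induced ketyl–enone cyclization of 4 (5-exo addition of the C3 ketyl to C5′) to the hydroxy ketone A3. A3 keeps a tertiary allylic hydroxyl at C3, next to the quaternary centre. Its removal must pass an allyl cation or radical that can accept hydrogen at C5 as well as at C3. C4′ would be set by external protonation of an enolate, and the enone radical anion can also couple through C5. Two deoxygenations would be needed where the chosen plan needs one.

**Alternative 3:** Cut C3–C5′ as an ene-type conjugate addition. Forward key step: Lewis-acid-promoted intramolecular ene reaction of the mixed dimer A4 (one half a 3-ene with 5α-H, the other the cyclopentenone), giving 8 directly. A4 is unsymmetrical, so it needs either a statistical cross-coupling of two different ketone enolates or several steps to differentiate the halves of 4. A cyclopentenone with a fully substituted β-carbon is a reluctant enophile, and the C4 cation can lose a proton to C15 or C3 as well as to C5. In the chosen plan one functional group in a symmetric precursor plays both roles.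

Key step: step 4

Remark (assumption): commercial (−)-α-santonin is the only chiral starting material; its C6, C7 and C11 centres pass unchanged into both halves of 15.

## Route

Step 1
Reactants: 1 (−)-α-santonin
Product: 2 O-acetylisophotosantonic lactone (10α-acetoxy-3-oxo-1αH-guai-4-en-6α,12-olide)
Conditions: hν (medium-pressure Hg lamp, Pyrex), glacial AcOH, N2, 15–20 °C
Reagents that add atoms: acetic acid, CC(O)=O
Why: Photochemical rearrangement of a cross-conjugated cyclohexadienone (santonin to isophotosantonic lactone type): C1–C5 bonding in the excited dienone is followed by acid-assisted cleavage of the C5–C10 cyclopropane bond with capture of acetate at C10 with inversion. This gives the 5-7 skeleton with 1α-H and 10α-OAc; C6, C7 and C11 are untouched.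

Step 2
Reactants: 2 O-acetylisophotosantonic lactone (two molecules)
Product: 4 2α,2′α-linked bis-enone (C2-symmetric dimer of 2 joined C2–C2′), via lithium dienolate 3 (not isolated)
Conditions: LDA (1.05 equiv), THF, −78 °C; then CuCl2 (1.1 equiv), DMF, −78 to −20 °C
Reagents that add atoms: none
Why: Kinetic α′-deprotonation of the cyclopentenone gives the cross-conjugated dienolate 3, and one-electron oxidation by CuCl2 with C–C coupling at C2 is the oxidative dimerization of ketone enolates to 1,4-diketones. Each end of the new bond should form on the α face, anti to C10 on the neighbouring C1, giving the 2S,2′S isomer (H-2 and H-2′ β) with the relative configuration the bicycle needs.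

Step 3
Reactants: 4 2α,2′α-linked bis-enone
Product: 5 3α,3′α-diol (both hydroxyls cis to the C2–C2′ bond)
Conditions: NaBH4, CeCl3·7H2O, MeOH–CH2Cl2 (3:1), −40 °C
Reagents that add atoms: none
Why: Luche reduction: cerium-assisted 1,2-hydride addition to the enones, leaving lactones and acetates. Hydride should enter each carbonyl on the β face, anti to the other half on the α face of the adjacent C2, so that both hydroxyls are α and both carbinol hydrogens β (3R,3′R).

Step 4
Reactants: 5 3α,3′α-diol
Product: 8 heptacyclic 3′-ketone (ring D closed; 4′α-methyl; 10α,10′α-diacetate), via allyl cation 6 (not isolated), via hydroxy carbenium ion 7 (not isolated)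
Conditions: TfOH (10 mol %), (CF3)2CHOH–CH2Cl2 (1:4), 0.01 M, −20 °C
Reagents that add atoms: none
Why: Proposed new method: acid removes water from either (equivalent) allylic alcohol of 5 to give the 2-methylcyclopentenyl cation 6, whose C3 terminus is held by the C2–C2′ bond over the α face of the second cyclopentenol; C5′ of the C4′=C5′ bond then adds to C3 (5-exo-trig cation–olefin closure of ring D, which with ring E makes the bicyclo[2.2.1]heptane) to give the tertiary β-hydroxy carbenium ion 7, and a suprafacial 1,2-shift of the exo (β) hydrogen from C3′ to C4′ ends the sequence as the protonated ketone, returning the proton so that the acid is catalytic. The closest known reaction types are the π-route to 2-norbornyl cations from cyclopentenylethyl cations, allyl-cation-initiated polyene cyclization and the pinacol-terminated Prins cyclization; what is new is their combination on a bis(cyclopentenol) in which one functional group is initiator on one half and terminator on the other. C3 and C5′ are set by the tether: the new bond can form only on the α faces that already carry the C2–C2′ bond (cis-fused bicyclo[3.3.0] on ring A, 1,3-cis bridge across ring E), which is the endo arrangement of 15. C4′ is set by chirality transfer from the C3′ carbinol of step 3: the hydrogen stays on the exo face, the favoured mode of 3,2-hydride shifts in norbornyl cations, and the methyl group is left endo. The selectivity needed is closure at C5′ and not at C4′ (both would give five-membered rings): cyclization is reversible, only the C4′ cation has a neighbouring carbinol that can terminate irreversibly, and the acyloxy-bearing C6′ disfavours charge at C5′. Return of a hydroxyl to the cation and elimination to cyclopentadienes are reversible under the protic conditions, the tertiary acetates and lactones should not ionize with catalytic acid at −20 °C, and because of the C2 symmetry it does not matter which half ionizes.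

Step 5
Reactants: 8 heptacyclic 3′-ketone
Product: 9 3′-tosylhydrazone of 8
Conditions: TsNHNH2 (1.5 equiv), EtOH, 50 °C
Reagents that add atoms: 4-methylbenzenesulfonohydrazide, Cc1ccc(cc1)S(=O)(=O)NN
Why: Condensation of the strained, unconjugated bicyclic ketone with tosylhydrazide; lactones and tertiary acetates are inert to it. Near-neutral conditions limit enolization toward C4′, and C2′ is a bridgehead that cannot enolize.

Step 6
Reactants: 9 3′-tosylhydrazone of 8
Product: 10 diacetate with C3′H2 (10,10′-bis-epi-15 diacetate)
Conditions: catecholborane (2.5 equiv), CHCl3, 0 °C; then NaOAc·3H2O, reflux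
Reagents that add atoms: none
Why: Tosylhydrazone reduction with catecholborane: hydroboration of C=N, then acetate-induced loss of sulfinate and of N2 from the diazene, turns C3′ into CH2. No enol or enolate is involved, so C4′ is kept, and lactones and acetates tolerate the reagent.

Step 7
Reactants: 10 diacetate with C3′H2
Product: 11 10,10′-bis-epi-15 (10α,10′α-diol)
Conditions: K2CO3, MeOH, 40 °C; then aq. HCl to pH 3
Reagents that add atoms: none
Why: Base-catalysed transesterification removes both tertiary acetates as methyl acetate. Any lactone opened by methoxide should reclose on acidification, and C11 is expected to keep its configuration.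

Step 8
Reactants: 11 10,10′-bis-epi-15
Product: 12 10(14),10′(14′)-bis(exocyclic alkene)
Conditions: SOCl2, pyridine, CH2Cl2, −30 °C
Reagents that add atoms: none
Why: Chlorosulfite formation and pyridine-mediated anti E2 elimination. H-1 and H-1′ are syn to the leaving groups and cannot be anti-periplanar, which excludes the Δ1(10) isomers; the methyl hydrogens are the most accessible anti hydrogens, so the exocyclic alkenes should predominate. The wrongly configured C10 centres are erased.

Step 9
Reactants: 12 10(14),10′(14′)-bis(exocyclic alkene)
Product: 14 14,14′-dinor-10,10′-diketone, via tetraol 13 (not isolated)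
Conditions: OsO4 (2 mol %), NaIO4 (4.5 equiv), 2,6-lutidine, dioxane–H2O (3:1), 20 °C
Reagents that add atoms: osmium tetroxide, O=[Os](=O)(=O)=O; sodium periodate, [Na+].[O-]I(=O)(=O)=O
Why: Johnson–Lemieux oxidation: OsO4 should dihydroxylate the open 1,1-disubstituted alkenes much faster than the shielded tetrasubstituted C4=C5 bond, and periodate cleaves the diols of 13 to the ketones with loss of formaldehyde. 2,6-Lutidine buffers the medium so that C1 (α to the new ketone and allylic) is not epimerized.

Step 10
Reactants: 14 14,14′-dinor-10,10′-diketone
Product: 15 target CNP0182139.2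
Conditions: MeMgBr (6 equiv), CeCl3 (anhydrous, 6 equiv), THF, −78 °C; then aq. NH4Cl
Reagents that add atoms: methylmagnesium bromide, C[Mg]Br
Why: 1,2-Addition of the organocerium reagent made from MeMgBr and CeCl3, which is ketone-selective beside lactones and weakly basic, so C1 and C1′ are not enolized. Methyl should enter each carbonyl on the face syn to H-1 (H-1′): on the primed half the other face looks onto the C3′–C4′ bridge of the bicycle, on the unprimed half onto the β face of ring A. This places both hydroxyls β (10S,10′S).

## Compound list

1 | (−)-α-santonin, (3S,3aS,5aS,9bS)-3,5a,9-trimethyl-3a,5,5a,9b-tetrahydronaphtho[1,2-b]furan-2,8(3H,4H)-dione | C[C@H]1[C@@H]2CC[C@]3(C=CC(=O)C(=C3[C@H]2OC1=O)C)C | starting material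
2 | O-acetylisophotosantonic lactone, 10α-acetoxy-3-oxo-1αH-guai-4-en-6α,12-olide (1R,6S,7S,10R,11S; 11α-methyl) | CC1=C2[C@H]3OC(=O)[C@@H](C)[C@@H]3CC[C@@](C)(OC(C)=O)[C@@H]2CC1=O | intermediate
3 | lithium 2,4-dien-3-olate of 2 (cross-conjugated dienolate, C2=C3(OLi)–C4=C5) | CC1=C2[C@H]3OC(=O)[C@@H](C)[C@@H]3CC[C@@](C)(OC(C)=O)[C@@H]2C=C1O[Li] | intermediate (not isolated)
4 | 2α,2′α-linked bis-enone, 2,2′-bi(10α-acetoxy-3-oxo-1αH-guai-4-en-6α,12-olide) (2S,2′S; H-2 and H-2′ β; C2-symmetric) | O=C1C(C)=C2[C@H]3OC(=O)[C@@H](C)[C@@H]3CC[C@@](C)(OC(C)=O)[C@@H]2[C@H]1[C@H]1C(=O)C(C)=C2[C@H]3OC(=O)[C@@H](C)[C@@H]3CC[C@@](C)(OC(C)=O)[C@H]12 | intermediate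
5 | 3α,3′α-diol of 4 (3R,3′R; hydroxyls cis to the C2–C2′ bond, H-3 and H-3′ β) | O[C@H]1C(C)=C2[C@H]3OC(=O)[C@@H](C)[C@@H]3CC[C@@](C)(OC(C)=O)[C@@H]2[C@H]1[C@H]1[C@@H](O)C(C)=C2[C@H]3OC(=O)[C@@H](C)[C@@H]3CC[C@@](C)(OC(C)=O)[C@H]12 | intermediate
6 | allyl cation from 5 (one half ionized, charge shared by C3 and C5; other half unchanged) | [CH+]1C(C)=C2[C@H]3OC(=O)[C@@H](C)[C@@H]3CC[C@@](C)(OC(C)=O)[C@@H]2[C@H]1[C@H]1[C@@H](O)C(C)=C2[C@H]3OC(=O)[C@@H](C)[C@@H]3CC[C@@](C)(OC(C)=O)[C@H]12 | intermediate (not isolated)
7 | β-hydroxy carbenium ion (C3–C5′ bond formed, charge at C4′, 3′α-OH, 3′β-H) | CC1=C2[C@H]3OC(=O)[C@@H](C)[C@@H]3CC[C@@](C)(OC(C)=O)[C@@H]2[C@H]2[C@H]3[C@@H](O)[C+](C)[C@]4([C@@H]3[C@](C)(OC(C)=O)CC[C@H]3[C@H](C)C(=O)O[C@@H]34)[C@@H]12 | intermediate (not isolated)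
8 | heptacyclic 3′-ketone: skeleton and configuration of 15 with C3′=O, 4′α-methyl (endo), 4′β-H (exo), 10α,10′α-diacetoxy (both C10 centres epimeric to 15) | CC1=C2[C@H]3OC(=O)[C@@H](C)[C@@H]3CC[C@@](C)(OC(C)=O)[C@@H]2[C@H]2[C@H]3C(=O)[C@@H](C)[C@]4([C@@H]3[C@](C)(OC(C)=O)CC[C@H]3[C@H](C)C(=O)O[C@@H]34)[C@@H]12 | intermediate
9 | 3′-tosylhydrazone of 8 (C=N geometry not defined) | CC1=C2[C@H]3OC(=O)[C@@H](C)[C@@H]3CC[C@@](C)(OC(C)=O)[C@@H]2[C@H]2[C@H]3C(=NNS(=O)(=O)c5ccc(C)cc5)[C@@H](C)[C@]4([C@@H]3[C@](C)(OC(C)=O)CC[C@H]3[C@H](C)C(=O)O[C@@H]34)[C@@H]12 | intermediate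
10 | 10,10′-bis-epi-15 diacetate (C3′H2; 10α,10′α-diacetoxy) | CC1=C2[C@H]3OC(=O)[C@@H](C)[C@@H]3CC[C@@](C)(OC(C)=O)[C@@H]2[C@H]2[C@H]3C[C@@H](C)[C@]4([C@@H]3[C@](C)(OC(C)=O)CC[C@H]3[C@H](C)C(=O)O[C@@H]34)[C@@H]12 | intermediate
11 | 10,10′-bis-epi-15 (10α,10′α-dihydroxy, 10β,10′β-dimethyl) | CC1=C2[C@H]3OC(=O)[C@@H](C)[C@@H]3CC[C@@](C)(O)[C@@H]2[C@H]2[C@H]3C[C@@H](C)[C@]4([C@@H]3[C@](C)(O)CC[C@H]3[C@H](C)C(=O)O[C@@H]34)[C@@H]12 | intermediate
12 | 10(14),10′(14′)-bis(exocyclic alkene) from 11 | CC1=C2[C@H]3OC(=O)[C@@H](C)[C@@H]3CCC(=C)[C@@H]2[C@H]2[C@H]3C[C@@H](C)[C@]4([C@@H]3C(=C)CC[C@H]3[C@H](C)C(=O)O[C@@H]34)[C@@H]12 | intermediate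
13 | 10,14,10′,14′-tetraol from 12 (C10 and C10′ configuration of no consequence, left undefined) | CC1=C2[C@H]3OC(=O)[C@@H](C)[C@@H]3CCC(O)(CO)[C@@H]2[C@H]2[C@H]3C[C@@H](C)[C@]4([C@@H]3C(O)(CO)CC[C@H]3[C@H](C)C(=O)O[C@@H]34)[C@@H]12 | intermediate (not isolated)
14 | 14,14′-dinor-10,10′-diketone | CC1=C2[C@H]3OC(=O)[C@@H](C)[C@@H]3CCC(=O)[C@@H]2[C@H]2[C@H]3C[C@@H](C)[C@]4([C@@H]3C(=O)CC[C@H]3[C@H](C)C(=O)O[C@@H]34)[C@@H]12 | intermediate
15 | CNP0182139.2, guaiane numbering (1R,2S,3R,6S,7S,10S,11S,1′R,2′R,4′R,5′R,6′S,7′S,10′S,11′S); 10β,10′β-dihydroxy; 4′α-methyl | CC1=C2[C@H]3OC(=O)[C@@H](C)[C@@H]3CC[C@](C)(O)[C@@H]2[C@H]2[C@H]3C[C@@H](C)[C@]4([C@@H]3[C@@](C)(O)CC[C@H]3[C@H](C)C(=O)O[C@@H]34)[C@@H]12 | target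

## Step count and risk

Total step count: 10. Longest linear sequence: 10 steps (1 to 15); the route is linear because both halves come from 2.

Least certain steps:

**Step 4 (key step, proposed new method).** Most likely to go wrong: closure through C4′ instead of C5′; loss of the cation by elimination to cyclopentadienes that then oligomerize; ionization of a tertiary acetate; erosion of the C4′ configuration by acid-catalysed enolization of the product. All follow from using a free carbocation on a crowded, polyfunctional dimer.

Fallback in known chemistry, setting out from 4 and returning at 8. One of the two enones of 4 is reduced with a deficit of NaBH4 and CeCl3·7H2O (statistical; recovered 4 is recycled and over-reduced 5 is reoxidized to 4 with MnO2) to give the hydroxy enone F1. 1,1′-Thiocarbonyldiimidazole with DMAP converts its allylic alcohol into the imidazole-1-carbothioate F2. Slow addition of Bu3SnH and AIBN in benzene at 80 °C generates the C3 allyl radical, which adds 5-exo to C5′ of the intact enone. The α-keto radical at C4′ then takes hydrogen from the tin hydride, expected on the exo face because the endo face is covered by ring A, which gives 8.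

**Step 2.** Most likely to go wrong: incomplete or unselective coupling (α-chlorination by the copper salt, coupling on the β face at one end, γ-deprotonation with loss of the C10 acetate), because a hindered secondary enolate radical must dimerize. Fallback, from 2 back to 4: TMSOTf and Et3N in CH2Cl2 at 0 °C give the silyl dienol ether F3, which is used at once and coupled at C2 with Ag2O in DMSO; this changes the coupling partner from a lithium enolate to a neutral silyl enol ether.

**Step 3.** Most likely to go wrong: poor facial selectivity, because the β face of each carbonyl is also flanked by the C10 substituents. Hydride delivery syn to the C2 substituent would place the carbinol hydrogens α, and these hydrogens later fix C4′. Fallback, from 4 back to 5: the 3β,3′β-diol F4 formed in that case is inverted by a Mitsunobu reaction (4-nitrobenzoic acid, PPh3, DIAD; SN2 at C3 since C5 is fully substituted) to the 3α,3′α-bis(4-nitrobenzoate) F5, and methanolysis (K2CO3, MeOH, 0 °C, which leaves the tertiary acetates) gives 5.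

**Step 8.** Most likely to go wrong: elimination toward C9, giving endocyclic alkenes, because an anti hydrogen on C9 may be available in the flexible seven-membered rings. Fallback, from 11 back to 12: TMSBr in CH2Cl2 converts both tertiary alcohols into the tertiary bromides F6, and E2 elimination with potassium tert-butoxide in THF–tert-butanol, a bulky base that favours Hofmann orientation, takes the methyl hydrogens.

**Step 10.** Most likely to go wrong: addition to one or both ketones from the β face, which would return the 10-epi configuration, because the facial bias on the unprimed half rests on a conformational estimate. Fallback, from 12 directly to 15 (13 and 14 are bypassed): Mukaiyama hydration of the two exocyclic alkenes (Co(acac)2, PhSiH3, O2, then reductive work-up) places oxygen rather than carbon on the open face, so it is complementary to the ketone addition. Whichever face proves open, one of the two methods gives the 10β-alcohols; the tetrasubstituted C4=C5 bond should be inert to hydrogen atom transfer.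

## Further compounds

F1 | step 4 | mono-reduced dimer: 3α-hydroxy-4-ene half joined 2α,2′α to the unchanged enone half | O[C@H]1C(C)=C2[C@H]3OC(=O)[C@@H](C)[C@@H]3CC[C@@](C)(OC(C)=O)[C@@H]2[C@H]1[C@H]1C(=O)C(C)=C2[C@H]3OC(=O)[C@@H](C)[C@@H]3CC[C@@](C)(OC(C)=O)[C@H]12
F2 | step 4 | O-(imidazole-1-carbothioyl) derivative of F1 | S=C(n1ccnc1)O[C@H]1C(C)=C2[C@H]3OC(=O)[C@@H](C)[C@@H]3CC[C@@](C)(OC(C)=O)[C@@H]2[C@H]1[C@H]1C(=O)C(C)=C2[C@H]3OC(=O)[C@@H](C)[C@@H]3CC[C@@](C)(OC(C)=O)[C@H]12
F3 | step 2 | 3-trimethylsilyloxy-2,4-diene (silyl dienol ether of 2) | CC1=C2[C@H]3OC(=O)[C@@H](C)[C@@H]3CC[C@@](C)(OC(C)=O)[C@@H]2C=C1O[Si](C)(C)C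
F4 | step 3 | 3β,3′β-diol, the C3 and C3′ epimer of 5 | O[C@@H]1C(C)=C2[C@H]3OC(=O)[C@@H](C)[C@@H]3CC[C@@](C)(OC(C)=O)[C@@H]2[C@H]1[C@H]1[C@H](O)C(C)=C2[C@H]3OC(=O)[C@@H](C)[C@@H]3CC[C@@](C)(OC(C)=O)[C@H]12
F5 | step 3 | 3α,3′α-bis(4-nitrobenzoate) of 5 | [O-][N+](=O)c1ccc(cc1)C(=O)O[C@H]1C(C)=C2[C@H]3OC(=O)[C@@H](C)[C@@H]3CC[C@@](C)(OC(C)=O)[C@@H]2[C@H]1[C@H]1[C@@H](OC(=O)c4ccc(cc4)[N+]([O-])=O)C(C)=C2[C@H]3OC(=O)[C@@H](C)[C@@H]3CC[C@@](C)(OC(C)=O)[C@H]12
F6 | step 8 | 10,10′-dibromide from 11 (C10 and C10′ configuration undefined) | CC1=C2[C@H]3OC(=O)[C@@H](C)[C@@H]3CCC(C)(Br)[C@@H]2[C@H]2[C@H]3C[C@@H](C)[C@]4([C@@H]3C(C)(Br)CC[C@H]3[C@H](C)C(=O)O[C@@H]34)[C@@H]12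
F0 | step 10 | none | none
A1 | alternative 1 | 10α-acetoxy-1αH-guaia-2,4-dien-6α,12-olide (cyclopentadiene monomer) | CC1=C2[C@H]3OC(=O)[C@@H](C)[C@@H]3CC[C@@](C)(OC(C)=O)[C@@H]2C=C1
A2 | alternative 1 | endo [4+2] dimer of A1 with C3′=C4′ (norbornene diacetate) | CC1=C2[C@H]3OC(=O)[C@@H](C)[C@@H]3CC[C@@](C)(OC(C)=O)[C@@H]2[C@H]2[C@H]3C=C(C)[C@]4([C@@H]3[C@](C)(OC(C)=O)CC[C@H]3[C@H](C)C(=O)O[C@@H]34)[C@@H]12
A3 | alternative 2 | 3β-hydroxy analogue of 8 (tertiary allylic alcohol at C3, ketone at C3′; C4′ drawn as required) | CC1=C2[C@H]3OC(=O)[C@@H](C)[C@@H]3CC[C@@](C)(OC(C)=O)[C@@H]2[C@H]2[C@H]3C(=O)[C@@H](C)[C@]4([C@@H]3[C@](C)(OC(C)=O)CC[C@H]3[C@H](C)C(=O)O[C@@H]34)[C@@]12O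
A4 | alternative 3 | mixed dimer: 5αH-guai-3-ene half joined 2α,2′α to the cyclopentenone half | C1=C(C)[C@@H]2[C@H]3OC(=O)[C@@H](C)[C@@H]3CC[C@@](C)(OC(C)=O)[C@@H]2[C@H]1[C@H]1C(=O)C(C)=C2[C@H]3OC(=O)[C@@H](C)[C@@H]3CC[C@@](C)(OC(C)=O)[C@H]12
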